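The route rests on cutting the C2–C1' bond. In the target the C3 oxygen and C1' sit cis on the dihydrofuran ring, so O(C3), C3, C2, C1' and the aldehyde carbon can be drawn as a γ-lactone, and C2–H is an ether C–H next to O1. A dirhodium carbene tethered to the C3 oxygen therefore inserts into the syn C2–H bond. This forms C2–C1', closes the cis-fused lactone and copies the C3 configuration onto C2 in one operation. The precursor is the diazo(phosphono)acetate of an enantiopure 2,3-dihydrobenzofuran-3-ol whose C5 side-chain carbinol is masked as a triethylsilyl ether. Both carbinol centres come from catalytic transfer hydrogenations.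

Key step: step 7

Locants: dihydrobenzofuran numbering is used throughout (O1, C2, C3, C3a, C4–C7, C7a; the benzo ring is ring A). C1' is the carbon on C2 and C1'' is the carbinol carbon on C5.

Assumption: the Ru–TsDPEN catalysts are taken to read the benzofuran-3(2H)-one carbonyl as they read 1-indanone and 4-chromanone, with ring A in the aryl site.

Design points:
- **Catalyst hand.** The target is 2R,3R (cis) and 1''R. At C3 the atom C2 outranks C3a, so 3R and 1''R are opposite in the aryl/alkyl spatial sense. The two ketone reductions therefore need catalysts of opposite hand and are run one after the other.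
- **Silyl groups.** The side-chain alcohol travels as a triethylsilyl ether and the later primary allylic alcohol as a tert-butyldiphenylsilyl ether. A secondary silyl ether can be removed beside a primary one only if it is much the more labile of the two. Mild cleavage also spares the ionisable p-alkoxybenzylic C1''–O bond.
- **Enal last.** CH2=C(CHO)–C2H(OAr) is an allylic aryl ether open to SN2' attack by nucleophilic amines, so the enal is unveiled last under neutral conditions.

Step 1
Reactants: 1 5-bromo-1-benzofuran-3(2H)-one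
Product: 2 (3R)-5-bromo-2,3-dihydro-1-benzofuran-3-ol
Conditions: RuCl[(S,S)-TsDPEN](p-cymene) (1 mol %), HCO2H/Et3N (5:2), CH2Cl2, rt
Reagents that add atoms: none
Why: Noyori–Ikariya asymmetric transfer hydrogenation of a benzo-fused aryl ketone, in which the CH/π contact between p-cymene and ring A fixes the carbonyl face that receives hydride, and the (S,S) ligand gives the arrangement labelled R here only because C2 (O,H,H) outranks C3a.

Step 2
Reactants: 2 (3R)-5-bromo-2,3-dihydro-1-benzofuran-3-ol; 3 tributyl(1-ethoxyvinyl)stannane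
Product: 5 (3R)-5-acetyl-2,3-dihydro-1-benzofuran-3-ol, via ethoxyvinyl arene 4 (not isolated)
Conditions: Pd(PPh3)4 (5 mol %), toluene, 100 °C; then 0.1 M aq HCl, THF, 0 °C, short contact
Reagents that add atoms: tributyl(1-ethoxyvinyl)stannane (3), C=C(OCC)[Sn](CCCC)(CCCC)CCCC; water, O
Why: The Migita–Kosugi–Stille coupling tolerates the free alcohol, and the donor-substituted aryl enol ether hydrolyses in dilute cold acid far faster than the C3 carbinol can lose water toward the benzofuran, so C3 is untouched.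

Step 3
Reactants: 5 (3R)-5-acetyl-2,3-dihydro-1-benzofuran-3-ol; 6 2-(diethoxyphosphoryl)acetic acid
Product: 7 (3R)-5-acetyl-2,3-dihydro-1-benzofuran-3-yl 2-(diethoxyphosphoryl)acetate
Conditions: DCC, DMAP (cat.), CH2Cl2, 0 °C → rt
Reagents that add atoms: 2-(diethoxyphosphoryl)acetic acid (6), CCOP(=O)(CC(=O)O)OCC
Why: Steglich esterification acylates at oxygen, so the C3–O bond and its configuration are kept, and the ester installs the future carbene tether while marking the C3 oxygen as different from the alcohol made next.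

Step 4
Reactants: 7 (3R)-5-acetyl-2,3-dihydro-1-benzofuran-3-yl 2-(diethoxyphosphoryl)acetate
Product: 8 (3R)-5-[(1R)-1-hydroxyethyl]-2,3-dihydro-1-benzofuran-3-yl 2-(diethoxyphosphoryl)acetate
Conditions: RuCl[(R,R)-TsDPEN](p-cymene) (1–2 mol %), HCO2H/Et3N (5:2), CH2Cl2, rt
Reagents that add atoms: none
Why: Noyori–Ikariya transfer hydrogenation of a p-alkoxyacetophenone-type ketone, in which the (R,R) ligand sets 1''R under catalyst control because C3 is remote and, as an ester, cannot be dehydrogenated by the catalyst of opposite hand.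

Step 5
Reactants: 8 (3R)-5-[(1R)-1-hydroxyethyl]-2,3-dihydro-1-benzofuran-3-yl 2-(diethoxyphosphoryl)acetate
Product: 9 (3R)-5-[(1R)-1-(triethylsilyloxy)ethyl]-2,3-dihydro-1-benzofuran-3-yl 2-(diethoxyphosphoryl)acetate
Conditions: Et3SiCl, imidazole, CH2Cl2, 0 °C
Reagents that add atoms: chlorotriethylsilane, CC[Si](Cl)(CC)CC
Why: Standard O-silylation removes the O–H bond that would otherwise trap the carbene, and it does not touch the C1''–O bond.

Step 6
Reactants: 9 (3R)-5-[(1R)-1-(triethylsilyloxy)ethyl]-2,3-dihydro-1-benzofuran-3-yl 2-(diethoxyphosphoryl)acetate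
Product: 10 (3R)-5-[(1R)-1-(triethylsilyloxy)ethyl]-2,3-dihydro-1-benzofuran-3-yl 2-diazo-2-(diethoxyphosphoryl)acetate
Conditions: 4-acetamidobenzenesulfonyl azide, DBU (1.1 equiv), MeCN, 0 °C → rt
Reagents that add atoms: 4-acetamidobenzenesulfonyl azide, CC(=O)Nc1ccc(cc1)S(=O)(=O)N=[N+]=[N-]
Why: Regitz diazo transfer occurs at the only acidic position, the doubly activated phosphonoacetate CH2, and the short cold exposure to the amidine base leaves the C3 ester and both stereocentres alone.

Step 7
Reactants: 10 (3R)-5-[(1R)-1-(triethylsilyloxy)ethyl]-2,3-dihydro-1-benzofuran-3-yl 2-diazo-2-(diethoxyphosphoryl)acetate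
Product: 11 (3R,3aS,8bR)-3-(diethoxyphosphoryl)-7-[(1R)-1-(triethylsilyloxy)ethyl]-3,3a-dihydrofuro[3,2-b][1]benzofuran-2(8bH)-one (cis-fused; C3a = former C2, C8b = former C3; phosphorus on the convex face)
Conditions: Rh2(OAc)4 (2 mol %), ClCH2CH2Cl (0.01 M), reflux, slow addition of 10
Reagents that add atoms: none
Why: Rh2(OAc)4 binds the diazo carbon, N2 departs, and the electrophilic rhodium-bound carbene enters the C2–H bond in a concerted three-centre event with hydride-transfer character that donation from the O1 lone pair supports. The closest known reaction type is the intramolecular dirhodium-catalysed C–H insertion of diazoacetates and diazo(phosphono)acetates of secondary alcohols next to an ether oxygen, which delivers γ-lactones. The one new ring, the lactone O–C3–C2–C1'–C(=O), closes by 1,5-insertion through a five-membered array. C2 is governed by the preset C3 centre, since the tether reaches only the C2 hydrogen on the face of the ester oxygen and insertion goes with retention, so C1' ends cis to the C3 oxygen and a trans-fused bicyclo[3.3.0] product is out of reach; C1' is an acidic, epimerisable centre expected to settle with phosphorus on the convex face, and it is erased in step 8. The step needs site selectivity over C3–H (four-membered lactone), over addition to the C3a=C4 bond of ring A and over the ethoxy C–H bonds, and this is secured by ether activation of C2–H, by the ring-size preference and by the phosphoryl group, which lowers the electrophilicity of the carbene, while high dilution holds back carbene dimerisation.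

Step 8
Reactants: 11 (3R,3aS,8bR)-3-(diethoxyphosphoryl)-7-[(1R)-1-(triethylsilyloxy)ethyl]-3,3a-dihydrofuro[3,2-b][1]benzofuran-2(8bH)-one
Product: 12 (3aR,8bR)-3-methylidene-7-[(1R)-1-(triethylsilyloxy)ethyl]-3,3a-dihydrofuro[3,2-b][1]benzofuran-2(8bH)-one
Conditions: 37% aq HCHO (excess), K2CO3, THF, 0 °C
Reagents that add atoms: formaldehyde, C=O
Why: Horner–Wadsworth–Emmons methylenation of an α-phosphono-γ-lactone needs only carbonate, the stabilised anion is trapped quickly by excess formaldehyde, and any reversible loss of the O1 aryloxide would re-close by 5-exo oxa-Michael addition to the same cis-fused ring.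

Step 9
Reactants: 12 (3aR,8bR)-3-methylidene-7-[(1R)-1-(triethylsilyloxy)ethyl]-3,3a-dihydrofuro[3,2-b][1]benzofuran-2(8bH)-one
Product: 13 (2R,3R)-2-(3-hydroxyprop-1-en-2-yl)-5-[(1R)-1-(triethylsilyloxy)ethyl]-2,3-dihydro-1-benzofuran-3-ol
Conditions: i-Bu2AlH (3.5 equiv), CH2Cl2, −78 → 0 °C; aq potassium sodium tartrate
Reagents that add atoms: none
Why: i-Bu2AlH reduces α-methylene-γ-lactones in 1,2-fashion through the lactol aluminate and the hydroxy enal to the 2-methylene-1,4-diol, leaving the alkene, the aryl ether, the silyl ether and the C2/C3 centres unchanged.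

Step 10
Reactants: 13 (2R,3R)-2-(3-hydroxyprop-1-en-2-yl)-5-[(1R)-1-(triethylsilyloxy)ethyl]-2,3-dihydro-1-benzofuran-3-ol
Product: 15 (2R,3R)-2-[3-(tert-butyldiphenylsilyloxy)prop-1-en-2-yl]-5-[(1R)-1-(triethylsilyloxy)ethyl]-2,3-dihydro-1-benzofuran-3-yl acetate, via primary TBDPS ether 14 (not isolated)
Conditions: t-BuPh2SiCl (1.05 equiv), Et3N, DMAP (cat.), CH2Cl2, 0 °C → rt; then Ac2O, rt
Reagents that add atoms: tert-butyl(chloro)diphenylsilane, CC(C)(C)[Si](Cl)(c1ccccc1)c1ccccc1; acetic anhydride, CC(=O)OC(C)=O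
Why: The bulky chlorosilane selects the primary over the hindered secondary alcohol, and the same Et3N/DMAP medium then acetylates the remaining C3 hydroxyl at oxygen, so both operations are routine and leave every C–O stereocentre intact.

Step 11
Reactants: 15 (2R,3R)-2-[3-(tert-butyldiphenylsilyloxy)prop-1-en-2-yl]-5-[(1R)-1-(triethylsilyloxy)ethyl]-2,3-dihydro-1-benzofuran-3-yl acetate
Product: 16 (2R,3R)-2-[3-(tert-butyldiphenylsilyloxy)prop-1-en-2-yl]-5-[(1R)-1-hydroxyethyl]-2,3-dihydro-1-benzofuran-3-yl acetate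
Conditions: HF·pyridine, excess pyridine, THF, 0 °C
Reagents that add atoms: none
Why: Chemoselective desilylation rests on the large lability gap between a triethylsilyl and a tert-butyldiphenylsilyl ether, and the pyridine-buffered fluoride attacks silicon, so the C1''–O bond, the acetate and the configuration at C1'' persist.

Step 12
Reactants: 16 (2R,3R)-2-[3-(tert-butyldiphenylsilyloxy)prop-1-en-2-yl]-5-[(1R)-1-hydroxyethyl]-2,3-dihydro-1-benzofuran-3-yl acetate; 17 angelic acid [(2Z)-2-methylbut-2-enoic acid]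
Product: 19 (1R)-1-{(2R,3R)-3-acetoxy-2-[3-(tert-butyldiphenylsilyloxy)prop-1-en-2-yl]-2,3-dihydro-1-benzofuran-5-yl}ethyl (2Z)-2-methylbut-2-enoate, via angelic 2,4,6-trichlorobenzoic anhydride 18 (not isolated)
Conditions: 17, 2,4,6-Cl3C6H2COCl, Et3N, toluene, rt; filter; then 16, 75 °C, no DMAP
Reagents that add atoms: angelic acid (17), C/C=C(/C)C(=O)O
Why: Yamaguchi-type mixed-anhydride esterification directs the alcohol to the unshielded angeloyl carbonyl, and leaving out nucleophilic catalysts removes the addition–elimination path that turns angelates into tiglates, while acylation at oxygen retains 1''R.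

Step 13
Reactants: 19 (1R)-1-{(2R,3R)-3-acetoxy-2-[3-(tert-butyldiphenylsilyloxy)prop-1-en-2-yl]-2,3-dihydro-1-benzofuran-5-yl}ethyl (2Z)-2-methylbut-2-enoate
Product: 20 (1R)-1-[(2R,3R)-3-acetoxy-2-(3-hydroxyprop-1-en-2-yl)-2,3-dihydro-1-benzofuran-5-yl]ethyl (2Z)-2-methylbut-2-enoate
Conditions: Bu4NF, AcOH (1:1), THF, 0 °C → rt
Reagents that add atoms: none
Why: Fluoride-induced desilylation buffered with acetic acid is close to neutral, so neither ester is cleaved or shifted and no acetic acid is lost toward the benzofuran.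

Step 14
Reactants: 20 (1R)-1-[(2R,3R)-3-acetoxy-2-(3-hydroxyprop-1-en-2-yl)-2,3-dihydro-1-benzofuran-5-yl]ethyl (2Z)-2-methylbut-2-enoate
Product: 21 (1R)-1-[(2R,3R)-3-acetoxy-2-(3-oxoprop-1-en-2-yl)-2,3-dihydro-1-benzofuran-5-yl]ethyl (2Z)-2-methylbut-2-enoate (target)
Conditions: activated MnO2 (excess), CH2Cl2, rt
Reagents that add atoms: none
Why: Heterogeneous MnO2 oxidation of the only free, primary allylic alcohol stops at the enal under neutral, amine-free conditions, so the sensitive 2-substituted acrolein unit and all three stereocentres are left as they are.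

Compound list
1 | 5-bromo-1-benzofuran-3(2H)-one | O=C1COc2ccc(Br)cc21 | starting material
2 | (3R)-5-bromo-2,3-dihydro-1-benzofuran-3-ol | C1Oc2ccc(Br)cc2[C@H]1O | intermediate
3 | tributyl(1-ethoxyvinyl)stannane | C=C(OCC)[Sn](CCCC)(CCCC)CCCC | starting material
4 | (3R)-5-(1-ethoxyvinyl)-2,3-dihydro-1-benzofuran-3-ol | C1Oc2ccc(C(=C)OCC)cc2[C@H]1O | intermediate
5 | (3R)-5-acetyl-2,3-dihydro-1-benzofuran-3-ol | C1Oc2ccc(C(C)=O)cc2[C@H]1O | intermediate
6 | 2-(diethoxyphosphoryl)acetic acid | CCOP(=O)(CC(=O)O)OCC | starting material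
7 | (3R)-5-acetyl-2,3-dihydro-1-benzofuran-3-yl 2-(diethoxyphosphoryl)acetate | C1Oc2ccc(C(C)=O)cc2[C@H]1OC(=O)CP(=O)(OCC)OCC | intermediate
8 | (3R)-5-[(1R)-1-hydroxyethyl]-2,3-dihydro-1-benzofuran-3-yl 2-(diethoxyphosphoryl)acetate | C1Oc2ccc([C@@H](C)O)cc2[C@H]1OC(=O)CP(=O)(OCC)OCC | intermediate
9 | (3R)-5-[(1R)-1-(triethylsilyloxy)ethyl]-2,3-dihydro-1-benzofuran-3-yl 2-(diethoxyphosphoryl)acetate | C1Oc2ccc([C@@H](C)O[Si](CC)(CC)CC)cc2[C@H]1OC(=O)CP(=O)(OCC)OCC | intermediate
10 | (3R)-5-[(1R)-1-(triethylsilyloxy)ethyl]-2,3-dihydro-1-benzofuran-3-yl 2-diazo-2-(diethoxyphosphoryl)acetate | C1Oc2ccc([C@@H](C)O[Si](CC)(CC)CC)cc2[C@H]1OC(=O)C(=[N+]=[N-])P(=O)(OCC)OCC | intermediate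
11 | (3R,3aS,8bR)-3-(diethoxyphosphoryl)-7-[(1R)-1-(triethylsilyloxy)ethyl]-3,3a-dihydrofuro[3,2-b][1]benzofuran-2(8bH)-one | CCOP(=O)(OCC)[C@@H]3[C@H]1Oc2ccc([C@@H](C)O[Si](CC)(CC)CC)cc2[C@H]1OC3=O | intermediate
12 | (3aR,8bR)-3-methylidene-7-[(1R)-1-(triethylsilyloxy)ethyl]-3,3a-dihydrofuro[3,2-b][1]benzofuran-2(8bH)-one | C=C3[C@H]1Oc2ccc([C@@H](C)O[Si](CC)(CC)CC)cc2[C@H]1OC3=O | intermediate
13 | (2R,3R)-2-(3-hydroxyprop-1-en-2-yl)-5-[(1R)-1-(triethylsilyloxy)ethyl]-2,3-dihydro-1-benzofuran-3-ol | C=C(CO)[C@H]1Oc2ccc([C@@H](C)O[Si](CC)(CC)CC)cc2[C@H]1O | intermediate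
14 | (2R,3R)-2-[3-(tert-butyldiphenylsilyloxy)prop-1-en-2-yl]-5-[(1R)-1-(triethylsilyloxy)ethyl]-2,3-dihydro-1-benzofuran-3-ol | C=C(CO[Si](c3ccccc3)(c3ccccc3)C(C)(C)C)[C@H]1Oc2ccc([C@@H](C)O[Si](CC)(CC)CC)cc2[C@H]1O | intermediate
15 | (2R,3R)-2-[3-(tert-butyldiphenylsilyloxy)prop-1-en-2-yl]-5-[(1R)-1-(triethylsilyloxy)ethyl]-2,3-dihydro-1-benzofuran-3-yl acetate | C=C(CO[Si](c3ccccc3)(c3ccccc3)C(C)(C)C)[C@H]1Oc2ccc([C@@H](C)O[Si](CC)(CC)CC)cc2[C@H]1OC(C)=O | intermediate
16 | (2R,3R)-2-[3-(tert-butyldiphenylsilyloxy)prop-1-en-2-yl]-5-[(1R)-1-hydroxyethyl]-2,3-dihydro-1-benzofuran-3-yl acetate | C=C(CO[Si](c3ccccc3)(c3ccccc3)C(C)(C)C)[C@H]1Oc2ccc([C@@H](C)O)cc2[C@H]1OC(C)=O | intermediate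
17 | angelic acid, (2Z)-2-methylbut-2-enoic acid | C/C=C(/C)C(=O)O | starting material
18 | (2Z)-2-methylbut-2-enoic 2,4,6-trichlorobenzoic anhydride | C/C=C(/C)C(=O)OC(=O)c1c(Cl)cc(Cl)cc1Cl | intermediate
19 | (1R)-1-{(2R,3R)-3-acetoxy-2-[3-(tert-butyldiphenylsilyloxy)prop-1-en-2-yl]-2,3-dihydro-1-benzofuran-5-yl}ethyl (2Z)-2-methylbut-2-enoate | C=C(CO[Si](c3ccccc3)(c3ccccc3)C(C)(C)C)[C@H]1Oc2ccc([C@@H](C)OC(=O)/C(C)=C\C)cc2[C@H]1OC(C)=O | intermediate
20 | (1R)-1-[(2R,3R)-3-acetoxy-2-(3-hydroxyprop-1-en-2-yl)-2,3-dihydro-1-benzofuran-5-yl]ethyl (2Z)-2-methylbut-2-enoate | C=C(CO)[C@H]1Oc2ccc([C@@H](C)OC(=O)/C(C)=C\C)cc2[C@H]1OC(C)=O | intermediate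
21 | (1R)-1-[(2R,3R)-3-acetoxy-2-(3-oxoprop-1-en-2-yl)-2,3-dihydro-1-benzofuran-5-yl]ethyl (2Z)-2-methylbut-2-enoate | C=C(C=O)[C@H]1Oc2ccc([C@@H](C)OC(=O)/C(C)=C\C)cc2[C@H]1OC(C)=O | target

Total step count: 14. Longest linear sequence: 14 steps, from 1 to 21.

Steps most likely to fail

**Step 7.**
- What may go wrong: the carbene may add to the C3a=C4 bond of ring A (Büchner-type cyclopropanation), attack an ethoxy C–H bond of the phosphonate, or dimerise faster than it inserts.
- Change of approach: the fallback gives up the phosphoryl group and uses an acceptor-only carbene on an electron-rich carboxamidate catalyst. That catalyst class favours C–H insertion over aromatic addition. The methylene carbon is then brought in afterwards without a discrete metal enolate.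
- Course: the fallback sets out from 9. K2CO3 in MeOH releases (3R)-5-[(1R)-1-(triethylsilyloxy)ethyl]-2,3-dihydro-1-benzofuran-3-ol F1. Glyoxylic acid chloride tosylhydrazone with PhNMe2 gives the glyoxylate tosylhydrazone ester F2, and added Et3N fragments it to the diazoacetate F3. Rh2(cap)4 in refluxing CH2Cl2 should close the unsubstituted cis-fused lactone F4 by the same syn C2–H insertion. Warming with tert-butoxybis(dimethylamino)methane gives the (E)-dimethylaminomethylidene lactone F5. Conjugate reduction with i-Bu2AlH at −78 °C, with loss of dimethylamine on work-up, brings the sequence back to the route at 12.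

**Step 12.**
- What may go wrong: the angeloyl unit may isomerise from Z to E during activation or acyl transfer, acylation by the hindered acid may be sluggish, or warm ionisation at the p-alkoxybenzylic C1'' may erode its configuration.
- Change of approach: the fallback builds the Z-alkene on the ester instead of transferring it.
- Course: the fallback sets out from 16. DCC coupling at 0 °C with 2-[bis(2,2,2-trifluoroethoxy)phosphoryl]propanoic acid gives the side-chain phosphonopropanoate F6, as both epimers at the phosphonate carbon. Still–Gennari olefination then forms the (Z)-2-methylbut-2-enoate and returns to the route at 19. Its conditions are KN(SiMe3)2 (1.0 equiv), 18-crown-6, THF, −78 °C, then acetaldehyde.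

**Step 4.**
- What may go wrong: hydride transfer to the donor-substituted aryl ketone may be slow. The C3 ester would then sit for a long time in a formic acid medium, where formolysis, ionisation toward the benzofuran or binding of the phosphonoacetate to ruthenium may take over.
- Change of approach: the fallback replaces metal-catalysed transfer hydrogenation by a Corey–Bakshi–Shibata reduction in an aprotic, acid-free medium.
- Course: the fallback sets out from 7. (S)-2-Methyl-CBS-oxazaborolidine (cat.) with BH3·SMe2 in THF at −20 °C should deliver the 1''R alcohol directly and rejoin the route at 8, with no new compound on the way.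

Further compounds
F1 | step 7 | (3R)-5-[(1R)-1-(triethylsilyloxy)ethyl]-2,3-dihydro-1-benzofuran-3-ol | C1Oc2ccc([C@@H](C)O[Si](CC)(CC)CC)cc2[C@H]1O
F2 | step 7 | (3R)-5-[(1R)-1-(triethylsilyloxy)ethyl]-2,3-dihydro-1-benzofuran-3-yl (2E)-2-(tosylhydrazinylidene)acetate | C1Oc2ccc([C@@H](C)O[Si](CC)(CC)CC)cc2[C@H]1OC(=O)/C=N/NS(=O)(=O)c1ccc(C)cc1
F3 | step 7 | (3R)-5-[(1R)-1-(triethylsilyloxy)ethyl]-2,3-dihydro-1-benzofuran-3-yl 2-diazoacetate | C1Oc2ccc([C@@H](C)O[Si](CC)(CC)CC)cc2[C@H]1OC(=O)C=[N+]=[N-]
F4 | step 7 | (3aR,8bR)-7-[(1R)-1-(triethylsilyloxy)ethyl]-3,3a-dihydrofuro[3,2-b][1]benzofuran-2(8bH)-one | O=C3C[C@H]1Oc2ccc([C@@H](C)O[Si](CC)(CC)CC)cc2[C@H]1O3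
F5 | step 7 | (3E,3aR,8bR)-3-[(dimethylamino)methylidene]-7-[(1R)-1-(triethylsilyloxy)ethyl]-3,3a-dihydrofuro[3,2-b][1]benzofuran-2(8bH)-one | CN(C)/C=C3\[C@H]1Oc2ccc([C@@H](C)O[Si](CC)(CC)CC)cc2[C@H]1OC3=O
F6 | step 12 | (1R)-1-{(2R,3R)-3-acetoxy-2-[3-(tert-butyldiphenylsilyloxy)prop-1-en-2-yl]-2,3-dihydro-1-benzofuran-5-yl}ethyl 2-[bis(2,2,2-trifluoroethoxy)phosphoryl]propanoate (both epimers at the phosphonate carbon) | C=C(CO[Si](c3ccccc3)(c3ccccc3)C(C)(C)C)[C@H]1Oc2ccc([C@@H](C)OC(=O)C(C)P(=O)(OCC(F)(F)F)OCC(F)(F)F)cc2[C@H]1OC(C)=O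
F0 | step 4 | none | none
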